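Cuts (chromene numbering of the target): the two indole N–H bonds are masked as N–Si. The pyran is cut at O1–C2 and C4–C4a, giving 3-methylbut-2-enal and a hydroquinone. The benzene ring is cut at C4a–C8a, giving a cyclobutenone. Cutting C5–C6 (vinyl–carbinol bond) and C8–C3' (ring–indole bond) then leads back to dimethyl squarate.
Enabling feature: the central ring is a hexasubstituted hydroquinone with the oxygen on C8a para to the OH on C6. Read as C8a(O)–C8(indol-3-yl)–C7(OMe)–C6(OH)–C5(indol-3-yl)–C4a, it matches C1(=O)–C2(indolyl)=C3(OMe)–C4(OH)–Cα(indolyl)=CβH2 of a 4-alkenyl-4-hydroxycyclobutenone, so only the C4a–C8a bond is missing.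
Forward order: the purchased four-membered ring takes up the C8 indole, then the C5 indole together with C5 and C4a. Heating expands it to the benzene ring, the pyran ring is annulated, and the nitrogens are freed last.
Stereochemistry: the target has no stereocentre, and its only non-aromatic C=C (C3=C4) is fixed in a six-membered ring. The single carbinol centre of the cyclobutenone is made racemic and is erased on aromatisation.

Key step: step 5

Remark: TIPS = triisopropylsilyl and Tris = 2,4,6-triisopropylbenzenesulfonyl. The four carbon building blocks, TIPSCl and TrisNHNH2 are taken as catalogue chemicals, and ring atoms carry the chromene numbers of the target throughout.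

Step 1
Reactants: 1 3-bromo-1-(triisopropylsilyl)indole; 2 dimethyl squarate (3,4-dimethoxycyclobut-3-ene-1,2-dione)
Product: 6 3-methoxy-4-[1-(triisopropylsilyl)indol-3-yl]cyclobut-3-ene-1,2-dione, via 3-lithio-1-(triisopropylsilyl)indole 3 (not isolated), via lithium alkoxide of the squarate 1,2-adduct 4 (not isolated), via adduct trifluoroacetate 5 (not isolated)
Conditions: 1, t-BuLi (2 equiv), THF, −78 °C; 2, THF, −78 °C; (CF3CO)2O, −78 °C; H2O, → rt
Reagents that add atoms: water, O
Why: Bromine–lithium exchange gives a 3-lithioindole that the bulky N-silyl group holds at C3, its 1,2-addition to one of the two equivalent squarate carbonyls is standard, and O-trifluoroacetylation of 4 allows ionisation to an indolyl- and methoxy-stabilised cyclobutenyl cation that takes up water at the remote enol-ether carbon and loses methanol (organolithium addition to a squarate ester with 1,3-carbonyl transposition); the racemic carbinol centre of 4 and 5 disappears in 6.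

Step 2
Reactants: 7 3-acetylindole
Product: 8 3-acetyl-1-(triisopropylsilyl)indole
Conditions: NaH, THF, 0 °C; TIPSCl, 0 °C → rt
Reagents that add atoms: triisopropylsilyl chloride, CC(C)[Si](Cl)(C(C)C)C(C)C
Why: N-silylation of a sodium indolide, in which N–H is the most acidic site and bonding at nitrogen keeps the indole aromatic; the TIPS group later shields C2 against base and electrophiles.

Step 3
Reactants: 8 3-acetyl-1-(triisopropylsilyl)indole
Product: 9 (E)-2,4,6-triisopropylbenzenesulfonylhydrazone of 3-acetyl-1-(triisopropylsilyl)indole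
Conditions: TrisNHNH2, PPTS (cat.), 4 Å MS, CH2Cl2, rt
Reagents that add atoms: 2,4,6-triisopropylbenzenesulfonohydrazide, NNS(=O)(=O)c1c(C(C)C)cc(C(C)C)cc1C(C)C
Why: Acid-catalysed hydrazone condensation in which a weak acid in an aprotic solvent spares the N–Si bond, and steric demand should place the sulfonamide nitrogen on the methyl side (E), the geometry that syn-directed deprotonation needs.

Step 4
Reactants: 9 trisylhydrazone of 3-acetyl-1-(triisopropylsilyl)indole; 6 3-methoxy-4-[1-(triisopropylsilyl)indol-3-yl]cyclobut-3-ene-1,2-dione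
Product: 12 racemic 4-hydroxy-3-methoxy-2-[1-(triisopropylsilyl)indol-3-yl]-4-{1-[1-(triisopropylsilyl)indol-3-yl]vinyl}cyclobut-2-en-1-one, via dilithiated hydrazone 10 (not isolated), via 1-[1-(triisopropylsilyl)indol-3-yl]vinyllithium 11 (not isolated)
Conditions: 9, n-BuLi (2.0 equiv), THF, −78 → 0 °C (N2 evolution); −78 °C, cannulate into 6, THF; aq NH4Cl
Reagents that add atoms: none
Why: Shapiro reaction followed by 1,2-addition of the organolithium to a cyclobutenedione: the methyl group is the only α-position of 9 and TIPS shields indole C2, so double deprotonation and loss of sulfinate and N2 can give only 11, which should attack the carbonyl next to C–OMe because the other carbonyl is the vinylogous-ester carbonyl (deactivated by the methoxy group through the ring C=C) and sits beside the bulkier indolyl group; the new carbinol centre forms as a racemate since nothing chiral is present.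

Step 5
Reactants: 12 racemic 4-hydroxy-3-methoxy-2-[1-(triisopropylsilyl)indol-3-yl]-4-{1-[1-(triisopropylsilyl)indol-3-yl]vinyl}cyclobut-2-en-1-one
Product: 15 2-methoxy-3,6-bis[1-(triisopropylsilyl)indol-3-yl]benzene-1,4-diol, via dienylketene 13 (not isolated), via cyclohexa-2,4-dienone 14 (not isolated)
Conditions: degassed p-xylene, 138 °C, Ar
Reagents that add atoms: none
Why: Heat breaks the C1–C4 bond of the cyclobutenone in a conrotatory 4π electrocyclic opening and gives dienylketene 13. The ketene carbon (future C8a) then bonds to the vinyl CH2 (future C4a) in a thermal disrotatory 6π electrocyclisation, the mode by which the single new six-membered ring closes, and keto–enol tautomerisation of dienone 14 gives the aromatic hydroquinone 15. This is the Moore rearrangement of 4-alkenyl-4-hydroxycyclobutenones to hydroquinones. The selectivity needed is torquoselectivity: the donor hydroxyl on C4 rotates outward, which turns the indolylvinyl group inward and places it cis to the ketene arm, so closure outruns lactonisation of the ketene by the hydroxyl. No stereocentre is created and the racemic carbinol centre is erased; no regiochemical choice arises because every ring atom already carries its substituent, and closure onto indole C2 would need a seven-membered transition state at a position buried by TIPS. Degassed solvent under argon holds the product at the hydroquinone oxidation level.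

Step 6
Reactants: 15 2-methoxy-3,6-bis[1-(triisopropylsilyl)indol-3-yl]benzene-1,4-diol; 16 3-methylbut-2-enal
Product: 18 7-methoxy-2,2-dimethyl-5,8-bis[1-(triisopropylsilyl)indol-3-yl]-2H-chromen-6-ol, via o-quinone methide 17 (not isolated)
Conditions: 16 (3 equiv), Ti(OiPr)4 (4 equiv), PhMe, −78 °C → rt, Ar
Reagents that add atoms: none
Why: Titanium-mediated chromene annulation of a phenol with an enal: the aryloxytitanium formed at the C8a–OH delivers the coordinated aldehyde to the only unsubstituted ring carbon (C4a, ortho to that oxygen and para to the C7 methoxy group), loss of water gives o-quinone methide 17 and oxa-6π electrocyclisation closes the pyran, while the C6–OH has no free ortho position and cannot compete.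

Step 7
Reactants: 18 7-methoxy-2,2-dimethyl-5,8-bis[1-(triisopropylsilyl)indol-3-yl]-2H-chromen-6-ol
Product: 19 kumbicin C, 5,8-di(1H-indol-3-yl)-7-methoxy-2,2-dimethyl-2H-chromen-6-ol
Conditions: Bu4NF (2.5 equiv), AcOH (2.5 equiv), THF, 0 °C → rt
Reagents that add atoms: none
Why: Fluoride-induced N-desilylation, in which fluoride attacks silicon, the expelled indolide is protonated at once by acetic acid, the buffer keeps the electron-rich C6 phenol from standing as its oxidisable phenoxide, and the chromene, methyl ether and phenol are inert.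

Compound list
1 | 3-bromo-1-(triisopropylsilyl)indole | CC(C)[Si](C(C)C)(C(C)C)n1cc(Br)c2ccccc12 | starting material
2 | dimethyl squarate | COC1=C(OC)C(=O)C1=O | starting material
3 | 3-lithio-1-(triisopropylsilyl)indole | [Li]c1cn([Si](C(C)C)(C(C)C)C(C)C)c2ccccc12 | intermediate
4 | racemic lithium 2,3-dimethoxy-4-oxo-1-[1-(triisopropylsilyl)indol-3-yl]cyclobut-2-en-1-olate | [Li]OC1(c2cn([Si](C(C)C)(C(C)C)C(C)C)c3ccccc23)C(OC)=C(OC)C1=O | intermediate
5 | racemic 2,3-dimethoxy-4-oxo-1-[1-(triisopropylsilyl)indol-3-yl]cyclobut-2-en-1-yl trifluoroacetate | O=C(OC1(c2cn([Si](C(C)C)(C(C)C)C(C)C)c3ccccc23)C(OC)=C(OC)C1=O)C(F)(F)F | intermediate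
6 | 3-methoxy-4-[1-(triisopropylsilyl)indol-3-yl]cyclobut-3-ene-1,2-dione | COC1=C(c2cn([Si](C(C)C)(C(C)C)C(C)C)c3ccccc23)C(=O)C1=O | intermediate
7 | 3-acetylindole | CC(=O)c1c[nH]c2ccccc12 | starting material
8 | 3-acetyl-1-(triisopropylsilyl)indole | CC(=O)c1cn([Si](C(C)C)(C(C)C)C(C)C)c2ccccc12 | intermediate
9 | (E)-N'-{1-[1-(triisopropylsilyl)indol-3-yl]ethylidene}-2,4,6-triisopropylbenzenesulfonohydrazide | C/C(=N\NS(=O)(=O)c1c(C(C)C)cc(C(C)C)cc1C(C)C)c1cn([Si](C(C)C)(C(C)C)C(C)C)c2ccccc12 | intermediate
10 | N,C-dilithiated hydrazone 9 (lithium on the sulfonamide nitrogen and on the former methyl carbon) | [Li]C/C(=N\N([Li])S(=O)(=O)c1c(C(C)C)cc(C(C)C)cc1C(C)C)c1cn([Si](C(C)C)(C(C)C)C(C)C)c2ccccc12 | intermediate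
11 | 1-[1-(triisopropylsilyl)indol-3-yl]vinyllithium | [Li]C(=C)c1cn([Si](C(C)C)(C(C)C)C(C)C)c2ccccc12 | intermediate
12 | racemic 4-hydroxy-3-methoxy-2-[1-(triisopropylsilyl)indol-3-yl]-4-{1-[1-(triisopropylsilyl)indol-3-yl]vinyl}cyclobut-2-en-1-one | O=C1C(c2cn([Si](C(C)C)(C(C)C)C(C)C)c3ccccc23)=C(OC)C1(O)C(=C)c1cn([Si](C(C)C)(C(C)C)C(C)C)c2ccccc12 | intermediate
13 | (3Z)-4-hydroxy-3-methoxy-2,5-bis[1-(triisopropylsilyl)indol-3-yl]hexa-1,3,5-trien-1-one (vinyl arm cis to the ketene arm) | O=C=C(c1cn([Si](C(C)C)(C(C)C)C(C)C)c2ccccc12)/C(OC)=C(/O)C(=C)c1cn([Si](C(C)C)(C(C)C)C(C)C)c2ccccc12 | intermediate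
14 | 4-hydroxy-3-methoxy-2,5-bis[1-(triisopropylsilyl)indol-3-yl]cyclohexa-2,4-dien-1-one | O=C1CC(c2cn([Si](C(C)C)(C(C)C)C(C)C)c3ccccc23)=C(O)C(OC)=C1c1cn([Si](C(C)C)(C(C)C)C(C)C)c2ccccc12 | intermediate
15 | 2-methoxy-3,6-bis[1-(triisopropylsilyl)indol-3-yl]benzene-1,4-diol | COc1c(O)c(-c2cn([Si](C(C)C)(C(C)C)C(C)C)c3ccccc23)cc(O)c1-c1cn([Si](C(C)C)(C(C)C)C(C)C)c2ccccc12 | intermediate
16 | 3-methylbut-2-enal | CC(C)=CC=O | starting material
17 | (6Z)-4-hydroxy-3-methoxy-6-(3-methylbut-2-enylidene)-2,5-bis[1-(triisopropylsilyl)indol-3-yl]cyclohexa-2,4-dien-1-one | O=C1C(c2cn([Si](C(C)C)(C(C)C)C(C)C)c3ccccc23)=C(OC)C(O)=C(c2cn([Si](C(C)C)(C(C)C)C(C)C)c3ccccc23)/C1=C/C=C(C)C | intermediate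
18 | 7-methoxy-2,2-dimethyl-5,8-bis[1-(triisopropylsilyl)indol-3-yl]-2H-chromen-6-ol | COc1c(O)c(-c2cn([Si](C(C)C)(C(C)C)C(C)C)c3ccccc23)c2c(c1-c1cn([Si](C(C)C)(C(C)C)C(C)C)c3ccccc13)OC(C)(C)C=C2 | intermediate
19 | kumbicin C | COc1c(O)c(-c2c[nH]c3ccccc23)c2c(c1-c1c[nH]c3ccccc13)OC(C)(C)C=C2 | target

Total step count: 7. Longest linear sequence: 6 steps (7 → 8 → 9 → 12 → 15 → 18 → 19).

Steps most likely to fail

1. Step 4: loss of site selectivity in the carbonyl addition. The indol-3-yl group is itself a strong π-donor and deactivates, through the ring C=C, the very carbonyl that has to be attacked, so the usual preference of alkoxycyclobutenediones may shrink.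
The fallback masks the carbonyl that must not react. It sets out from 2 and comes back at 12.
- Noyori ketalisation of 2 with 1,2-bis(trimethylsilyloxy)ethane and catalytic Me3SiOTf in CH2Cl2 would give the monoketal 2,3-dimethoxy-5,8-dioxaspiro[3.4]oct-2-en-1-one F1.
- Addition of lithioindole 3 to its single carbonyl, followed by the same (CF3CO)2O/water transposition as in step 1, would give 2-methoxy-3-[1-(triisopropylsilyl)indol-3-yl]-5,8-dioxaspiro[3.4]oct-2-en-1-one F2, whose only free carbonyl is the one next to C–OMe.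
- Vinyllithium 11 can then add nowhere else and would give racemic 2-methoxy-3-[1-(triisopropylsilyl)indol-3-yl]-1-{1-[1-(triisopropylsilyl)indol-3-yl]vinyl}-5,8-dioxaspiro[3.4]oct-2-en-1-ol F3.
- Mild aqueous acid (oxalic acid, wet THF, rt) would unmask the ketal to 12.

2. Step 6: slow C–C bond formation at C4a, which is crowded by the C5 indolyl group. Self-condensation of the enal and gradual oxidation of the hydroquinone would then take over.
The fallback forms the O–C bond first and lets a sigmatropic shift form the C–C bond. It sets out from 15 and comes back at 18.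
- Copper-catalysed O-alkylation with 3-chloro-3-methylbut-1-yne (DBU, CuCl2 cat., MeCN, 0 °C) should take the less hindered C8a–OH, which has one ortho hydrogen, rather than the C6–OH, which is flanked by OMe and indolyl. This would give 2-methoxy-4-[(2-methylbut-3-yn-2-yl)oxy]-3,6-bis[1-(triisopropylsilyl)indol-3-yl]phenol F4.
- Heating F4 in xylene at 140 °C starts an aromatic propargyl Claisen rearrangement onto C4a. Enolisation, a 1,5-hydrogen shift and oxa-6π closure then lead to 18.

3. Step 3: sluggish condensation at the vinylogous-amide carbonyl. Forcing it with stronger acid or heat brings loss of the N-silyl group and thermal decay of the sulfonyl hydrazide.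
The fallback reaches the same organolithium by tin–lithium exchange in place of the hydrazone. It sets out from 8 and comes back at 11.
- Kinetic enolisation and triflation of 8 (KN(SiMe3)2, PhNTf2, THF, −78 °C) would give 1-[1-(triisopropylsilyl)indol-3-yl]vinyl trifluoromethanesulfonate F5.
- Stannylation (Pd(PPh3)4, LiCl, (Bu3Sn)2, THF, reflux) would give tributyl{1-[1-(triisopropylsilyl)indol-3-yl]vinyl}stannane F6.
- n-BuLi in THF at −78 °C would convert F6 into 11, which is used as in step 4.

Further compounds
F1 | step 4 | 2,3-dimethoxy-5,8-dioxaspiro[3.4]oct-2-en-1-one | COC1=C(OC)C2(OCCO2)C1=O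
F2 | step 4 | 2-methoxy-3-[1-(triisopropylsilyl)indol-3-yl]-5,8-dioxaspiro[3.4]oct-2-en-1-one | COC1=C(c2cn([Si](C(C)C)(C(C)C)C(C)C)c3ccccc23)C2(OCCO2)C1=O
F3 | step 4 | racemic 2-methoxy-3-[1-(triisopropylsilyl)indol-3-yl]-1-{1-[1-(triisopropylsilyl)indol-3-yl]vinyl}-5,8-dioxaspiro[3.4]oct-2-en-1-ol | COC1=C(c2cn([Si](C(C)C)(C(C)C)C(C)C)c3ccccc23)C2(OCCO2)C1(O)C(=C)c1cn([Si](C(C)C)(C(C)C)C(C)C)c2ccccc12
F4 | step 6 | 2-methoxy-4-[(2-methylbut-3-yn-2-yl)oxy]-3,6-bis[1-(triisopropylsilyl)indol-3-yl]phenol | COc1c(O)c(-c2cn([Si](C(C)C)(C(C)C)C(C)C)c3ccccc23)cc(OC(C)(C)C#C)c1-c1cn([Si](C(C)C)(C(C)C)C(C)C)c2ccccc12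
F5 | step 3 | 1-[1-(triisopropylsilyl)indol-3-yl]vinyl trifluoromethanesulfonate | C=C(OS(=O)(=O)C(F)(F)F)c1cn([Si](C(C)C)(C(C)C)C(C)C)c2ccccc12
F6 | step 3 | tributyl{1-[1-(triisopropylsilyl)indol-3-yl]vinyl}stannane | C=C([Sn](CCCC)(CCCC)CCCC)c1cn([Si](C(C)C)(C(C)C)C(C)C)c2ccccc12
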